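**Plan**
- Retrosynthesis (octahydro-1H-indene numbering: C1 acetyl, C2 angelate, C4 methylidene, C6 epoxyangelate, C7 isopropyl): cut the two ester C–O bonds, then in one retro-step the ring bonds C1–C2 (ring A) and C3a–C7a (ring B).
- Enabling feature: the 4-methylidene next to C3a is the footprint of an allylsilane, C7a is β and C1 is α to the acetyl carbonyl, and the C2 carbinol is the aldol partner of C1. An open chain carrying a (Z)-allylsilane, an (E)-enone and an aldehyde can therefore fold into both rings in one Sakurai–aldol cascade.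
- Forward: the chain is built linearly (isovaleryl imide, benzyloxymethylation, chelation-controlled propargylation, silylmethyl-cupration with oxirane trapping, Wittig enone, aldehyde). Ring B and then ring A form in the cascade; the angelate and then the epoxyangelate go on last.
- Stereochemistry: C7 from the oxazolidinone auxiliary; C6 by 1,2-chelation control; alkene geometry from syn carbocupration; C3a, C7a, C1 and C2 from the cascade (chair, A(1,3) strain, closed aldol); the epoxide from a Sharpless epoxidation; the Z-enoate from angelic acid.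

Key step: step 14

Remark: methyl angelate, angelic acid and tributyl(propa-1,2-dien-1-yl)stannane are taken as commercial; all locants in the overview and in the Why lines refer to the octahydroindene numbering of the target.

**Step 1**
Reactants: 1 (4R)-4-benzyl-1,3-oxazolidin-2-one; 2 3-methylbutanoyl chloride
Product: 3 (4R)-4-benzyl-3-(3-methylbutanoyl)-1,3-oxazolidin-2-one
Conditions: n-BuLi, THF, −78 °C; then 2, −78 → 0 °C
Reagents that add atoms: none
Why: N-acylation of the lithiated oxazolidinone by the acid chloride (attachment of the Evans auxiliary) is routine and creates no stereocentre.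

**Step 2**
Reactants: 3 (4R)-4-benzyl-3-(3-methylbutanoyl)-1,3-oxazolidin-2-one; 4 benzyl chloromethyl ether
Product: 5 (4R)-4-benzyl-3-[(2S)-2-[(benzyloxy)methyl]-3-methylbutanoyl]-1,3-oxazolidin-2-one
Conditions: TiCl4, i-Pr2NEt, CH2Cl2, 0 °C; then 4, 0 °C
Reagents that add atoms: none
Why: Evans alkylation of the chelated (Z)-titanium enolate, in which the benzyl group of the (4R)-auxiliary blocks one face so that the electrophile adds to the other and sets the (2S) centre (the future C7).

**Step 3**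
Reactants: 5 (4R)-4-benzyl-3-[(2S)-2-[(benzyloxy)methyl]-3-methylbutanoyl]-1,3-oxazolidin-2-one
Product: 6 (2R)-2-[(benzyloxy)methyl]-3-methylbutan-1-ol
Conditions: LiBH4, MeOH (1 equiv), Et2O, 0 °C
Reagents that add atoms: none
Why: Reductive cleavage of the imide by LiBH4 should free the primary alcohol and return the auxiliary without touching the α-stereocentre (the descriptor changes only through the priorities).

**Step 4**
Reactants: 6 (2R)-2-[(benzyloxy)methyl]-3-methylbutan-1-ol
Product: 7 (2S)-2-[(benzyloxy)methyl]-3-methylbutanal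
Conditions: Dess–Martin periodinane, NaHCO3, CH2Cl2, 0 °C → rt
Reagents that add atoms: none
Why: Dess–Martin oxidation under buffered, non-basic conditions should give the α-branched aldehyde, which is used at once so that its α-centre does not epimerize.

**Step 5**
Reactants: 7 (2S)-2-[(benzyloxy)methyl]-3-methylbutanal; 8 tributyl(propa-1,2-dien-1-yl)stannane
Product: 9 (2S,3R)-1-(benzyloxy)-2-(propan-2-yl)hex-5-yn-3-ol
Conditions: MgBr2·OEt2, CH2Cl2, −20 °C; then 8
Reagents that add atoms: none
Why: Chelation-controlled SE2′ propargylation, in which MgBr2 bridges the aldehyde and benzyloxy oxygens in a six-membered chelate and the allenylstannane attacks the face opposite the isopropyl group, should give the 2,3-anti alcohol (3R, the future C6).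

**Step 6**
Reactants: 9 (2S,3R)-1-(benzyloxy)-2-(propan-2-yl)hex-5-yn-3-ol
Product: 10 {[(2S,3R)-1-(benzyloxy)-2-(propan-2-yl)hex-5-yn-3-yl]oxy}(tert-butyl)dimethylsilane
Conditions: TBSOTf, 2,6-lutidine, CH2Cl2, −78 → 0 °C
Reagents that add atoms: tert-butyldimethylsilyl trifluoromethanesulfonate, CC(C)(C)[Si](C)(C)OS(=O)(=O)C(F)(F)F
Why: Silylation with the silyl triflate and a hindered base protects the hindered secondary alcohol as an ether that should survive organocopper, dissolving-metal and Lewis-acid steps; no stereocentre is affected.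

**Step 7**
Reactants: 10 {[(2S,3R)-1-(benzyloxy)-2-(propan-2-yl)hex-5-yn-3-yl]oxy}(tert-butyl)dimethylsilane; 11 [(trimethylsilyl)methyl]magnesium chloride; 12 oxirane
Product: 14 (3Z,6R,7S)-8-(benzyloxy)-6-[(tert-butyldimethylsilyl)oxy]-7-(propan-2-yl)-4-[(trimethylsilyl)methyl]oct-3-en-1-ol, via alkenylcopper adduct 13 (not isolated)
Conditions: 11, CuBr·SMe2, Et2O/Me2S, −40 °C; then 10, −20 °C → rt; then 12, −30 → 0 °C; aq NH4Cl
Reagents that add atoms: none
Why: Carbocupration of the terminal alkyne is a syn addition that puts the silylmethyl group on the internal carbon and copper on the terminal one, and alkylation of the alkenylcopper by oxirane proceeds with retention, so the hydroxyethyl arm should end up cis to CH2SiMe3 (3Z).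

**Step 8**
Reactants: 14 (3Z,6R,7S)-8-(benzyloxy)-6-[(tert-butyldimethylsilyl)oxy]-7-(propan-2-yl)-4-[(trimethylsilyl)methyl]oct-3-en-1-ol
Product: 15 (3Z,6R,7S)-8-(benzyloxy)-6-[(tert-butyldimethylsilyl)oxy]-7-(propan-2-yl)-1-[(triethylsilyl)oxy]-4-[(trimethylsilyl)methyl]oct-3-ene
Conditions: Et3SiCl, imidazole, CH2Cl2, 0 °C
Reagents that add atoms: chlorotriethylsilane, CC[Si](Cl)(CC)CC
Why: Standard silylation of the primary alcohol gives a triethylsilyl ether that can later be removed in the presence of the secondary tert-butyldimethylsilyl ether.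

**Step 9**
Reactants: 15 (3Z,6R,7S)-8-(benzyloxy)-6-[(tert-butyldimethylsilyl)oxy]-7-(propan-2-yl)-1-[(triethylsilyl)oxy]-4-[(trimethylsilyl)methyl]oct-3-ene
Product: 16 (2S,3R,5Z)-3-[(tert-butyldimethylsilyl)oxy]-2-(propan-2-yl)-8-[(triethylsilyl)oxy]-5-[(trimethylsilyl)methyl]oct-5-en-1-ol
Conditions: Li, 4,4′-di-tert-butylbiphenyl, THF, −78 °C; then aq NH4Cl
Reagents that add atoms: none
Why: Reductive cleavage of the benzyl ether by the arene radical anion (dissolving-metal debenzylation) should spare the isolated trisubstituted alkene, the allylsilane and both silyl ethers, where hydrogenolysis could not be used.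

**Step 10**
Reactants: 16 (2S,3R,5Z)-3-[(tert-butyldimethylsilyl)oxy]-2-(propan-2-yl)-8-[(triethylsilyl)oxy]-5-[(trimethylsilyl)methyl]oct-5-en-1-ol
Product: 17 (2R,3R,5Z)-3-[(tert-butyldimethylsilyl)oxy]-2-(propan-2-yl)-8-[(triethylsilyl)oxy]-5-[(trimethylsilyl)methyl]oct-5-enal
Conditions: Dess–Martin periodinane, NaHCO3, CH2Cl2, 0 °C → rt
Reagents that add atoms: none
Why: Buffered Dess–Martin oxidation should give the aldehyde without epimerizing the α-centre or eliminating the β-silyloxy group (the descriptor at C2 changes only through the priorities).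

**Step 11**
Reactants: 17 (2R,3R,5Z)-3-[(tert-butyldimethylsilyl)oxy]-2-(propan-2-yl)-8-[(triethylsilyl)oxy]-5-[(trimethylsilyl)methyl]oct-5-enal; 18 1-(triphenyl-λ5-phosphanylidene)propan-2-one
Product: 19 (3E,5S,6R,8Z)-6-[(tert-butyldimethylsilyl)oxy]-5-(propan-2-yl)-11-[(triethylsilyl)oxy]-8-[(trimethylsilyl)methyl]undeca-3,8-dien-2-one
Conditions: toluene, 80 °C
Reagents that add atoms: none
Why: Wittig olefination with the stabilized acetylmethylene ylide should give the (E)-enone under neutral conditions that neither epimerize the α-centre nor eliminate the β-silyloxy group.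

**Step 12**
Reactants: 19 (3E,5S,6R,8Z)-6-[(tert-butyldimethylsilyl)oxy]-5-(propan-2-yl)-11-[(triethylsilyl)oxy]-8-[(trimethylsilyl)methyl]undeca-3,8-dien-2-one
Product: 20 (3E,5S,6R,8Z)-6-[(tert-butyldimethylsilyl)oxy]-11-hydroxy-5-(propan-2-yl)-8-[(trimethylsilyl)methyl]undeca-3,8-dien-2-one
Conditions: PPTS (cat.), MeOH/CH2Cl2, 0 °C
Reagents that add atoms: none
Why: Acid-catalysed methanolysis should remove the primary triethylsilyl ether selectively over the hindered secondary tert-butyldimethylsilyl ether, the acid being too weak to protodesilylate the allylsilane.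

**Step 13**
Reactants: 20 (3E,5S,6R,8Z)-6-[(tert-butyldimethylsilyl)oxy]-11-hydroxy-5-(propan-2-yl)-8-[(trimethylsilyl)methyl]undeca-3,8-dien-2-one
Product: 21 (3Z,6R,7S,8E)-6-[(tert-butyldimethylsilyl)oxy]-10-oxo-7-(propan-2-yl)-4-[(trimethylsilyl)methyl]undeca-3,8-dienal
Conditions: Dess–Martin periodinane, NaHCO3, CH2Cl2, 0 °C; crude aldehyde used at once
Reagents that add atoms: none
Why: Buffered Dess–Martin oxidation forms the β,γ-unsaturated aldehyde without base, so the double bond should not move into conjugation before the next step.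

**Step 14**
Reactants: 21 (3Z,6R,7S,8E)-6-[(tert-butyldimethylsilyl)oxy]-10-oxo-7-(propan-2-yl)-4-[(trimethylsilyl)methyl]undeca-3,8-dienal
Product: 23 1-[(1R,2S,3aR,6R,7S,7aR)-6-[(tert-butyldimethylsilyl)oxy]-2-hydroxy-4-methylidene-7-(propan-2-yl)octahydro-1H-inden-1-yl]ethan-1-one, via trichlorotitanium enolate 22 (not isolated)
Conditions: TiCl4 (1.2 equiv), 2,6-di-tert-butyl-4-methylpyridine (0.2 equiv), CH2Cl2 (0.005 M), −78 °C; aq NaHCO3
Reagents that add atoms: none
Why: Proposed new method: TiCl4 activates the (E)-enone and the nucleophilic terminus of the (Z)-allylsilane (future C3a) adds to the β-carbon (future C7a) with loss of Me3SiCl, which closes ring B and leaves the exocyclic methylene at C4 and the regiodefined trichlorotitanium enolate 22; this enolate then adds through its internal carbon (C1) to the tethered aldehyde (C2) and closes ring A. The closest known reactions are the intramolecular Sakurai cyclization of allylsilanes onto enones and the intermolecular tandem Sakurai–aldol reaction, in which the titanium enolate formed by conjugate allylation is trapped by an aldehyde; their union in a double ring closure is the new element. Ring B closes 6-exo-trig (the enone C=C is exocyclic to the forming ring) and ring A closes 5-(enolexo)-exo-trig. C3a and C7a should be set in a chair transition state that keeps the isopropyl group at C7 and the forming C7a side chain equatorial (silyloxy at C6 axial), the Z geometry of the allylsilane placing the CH2CHO arm equatorial and hence trans; C1 should be set by A(1,3) strain, which holds C7a–H in the plane of the enolate so that the aldehyde, delivered from the C3a side, bonds anti to C7; C2 should be set by a closed, titanium-bridged transition state that puts the hydroxyl cis to the acetyl group. The step needs chemoselectivity (enone before aldehyde) and aldol regioselectivity (C1, not the acetyl methyl): the aldehyde lies only two carbons from the nucleophilic carbon and cannot be reached by it, and the enolate is generated regiospecifically by the conjugate addition and does not equilibrate at −78 °C.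

**Step 15**
Reactants: 23 1-[(1R,2S,3aR,6R,7S,7aR)-6-[(tert-butyldimethylsilyl)oxy]-2-hydroxy-4-methylidene-7-(propan-2-yl)octahydro-1H-inden-1-yl]ethan-1-one; 24 (2Z)-2-methylbut-2-enoic acid (angelic acid)
Product: 26 (1R,2S,3aR,6R,7S,7aR)-1-acetyl-6-[(tert-butyldimethylsilyl)oxy]-4-methylidene-7-(propan-2-yl)octahydro-1H-inden-2-yl (2Z)-2-methylbut-2-enoate, via angelic 2,4,6-trichlorobenzoic anhydride 25 (not isolated)
Conditions: 24, 2,4,6-trichlorobenzoyl chloride, Et3N, toluene, rt; then 23, toluene, 75 °C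
Reagents that add atoms: none
Why: Yamaguchi-type esterification through the mixed anhydride 25 without a nucleophilic catalyst should acylate the secondary alcohol with the Z geometry intact, because no acylpyridinium species that could add reversibly to the enoate is formed.

**Step 16**
Reactants: 26 (1R,2S,3aR,6R,7S,7aR)-1-acetyl-6-[(tert-butyldimethylsilyl)oxy]-4-methylidene-7-(propan-2-yl)octahydro-1H-inden-2-yl (2Z)-2-methylbut-2-enoate
Product: 27 (1R,2S,3aR,6R,7S,7aR)-1-acetyl-6-hydroxy-4-methylidene-7-(propan-2-yl)octahydro-1H-inden-2-yl (2Z)-2-methylbut-2-enoate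
Conditions: HF·pyridine, pyridine, THF, 0 °C → rt
Reagents that add atoms: none
Why: Fluoride-mediated desilylation under weakly acidic conditions should free the C6 alcohol without the base that would trigger β-elimination of the angelate next to the ketone.

**Step 17**
Reactants: 28 methyl (2Z)-2-methylbut-2-enoate (methyl angelate)
Product: 29 (2Z)-2-methylbut-2-en-1-ol
Conditions: i-Bu2AlH, CH2Cl2, −78 → 0 °C
Reagents that add atoms: none
Why: 1,2-Reduction of the enoate by i-Bu2AlH should give the allylic alcohol with the Z geometry unchanged.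

**Step 18**
Reactants: 29 (2Z)-2-methylbut-2-en-1-ol
Product: 30 [(2R,3S)-2,3-dimethyloxiran-2-yl]methanol
Conditions: Ti(OiPr)4 (cat.), D-(−)-diethyl tartrate, t-BuOOH, 4 Å MS, CH2Cl2, −20 °C
Reagents that add atoms: tert-butyl hydroperoxide, CC(C)(C)OO
Why: Sharpless asymmetric epoxidation, in which the titanium–tartrate complex delivers oxygen to one face of the allylic alcohol, should give the (2R,3S)-epoxy alcohol with D-(−)-diethyl tartrate, the syn addition keeping the C3 methyl cis to CH2OH.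

**Step 19**
Reactants: 30 [(2R,3S)-2,3-dimethyloxiran-2-yl]methanol
Product: 31 (2S,3S)-2,3-dimethyloxirane-2-carboxylic acid
Conditions: RuCl3 hydrate (cat.), NaIO4, MeCN/CCl4/H2O, 0 °C → rt
Reagents that add atoms: sodium periodate, [Na+].[O-]I(=O)(=O)=O; water, O
Why: Catalytic RuO4 oxidation (Sharpless conditions) should take the primary alcohol to the acid and leave the trisubstituted epoxide intact, the descriptor at C2 changing from R to S only through the priorities.

**Step 20**
Reactants: 27 (1R,2S,3aR,6R,7S,7aR)-1-acetyl-6-hydroxy-4-methylidene-7-(propan-2-yl)octahydro-1H-inden-2-yl (2Z)-2-methylbut-2-enoate; 31 (2S,3S)-2,3-dimethyloxirane-2-carboxylic acid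
Product: 33 (1R,2S,3aR,6R,7S,7aR)-1-acetyl-4-methylidene-2-{[(2Z)-2-methylbut-2-enoyl]oxy}-7-(propan-2-yl)octahydro-1H-inden-6-yl (2S,3S)-2,3-dimethyloxirane-2-carboxylate, via epoxyangelic 2,4,6-trichlorobenzoic anhydride 32 (not isolated)
Conditions: 31, 2,4,6-trichlorobenzoyl chloride, Et3N, THF, rt; then 27, DMAP, toluene, rt
Reagents that add atoms: none
Why: Yamaguchi esterification with DMAP should acylate the hindered axial C6 alcohol with the α-quaternary acid at room temperature, with no new stereocentre and with the epoxide stable to these non-acidic conditions.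

**Compound list**
1 | (4R)-4-benzyl-1,3-oxazolidin-2-one | O=C1N[C@H](Cc2ccccc2)CO1 | starting material
2 | 3-methylbutanoyl chloride | CC(C)CC(=O)Cl | starting material
3 | (4R)-4-benzyl-3-(3-methylbutanoyl)-1,3-oxazolidin-2-one | CC(C)CC(=O)N1[C@H](Cc2ccccc2)COC1=O | intermediate
4 | benzyl chloromethyl ether | ClCOCc1ccccc1 | starting material
5 | (4R)-4-benzyl-3-[(2S)-2-[(benzyloxy)methyl]-3-methylbutanoyl]-1,3-oxazolidin-2-one | O=C([C@@H](C(C)C)COCc1ccccc1)N1[C@H](Cc2ccccc2)COC1=O | intermediate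
6 | (2R)-2-[(benzyloxy)methyl]-3-methylbutan-1-ol | OC[C@@H](C(C)C)COCc1ccccc1 | intermediate
7 | (2S)-2-[(benzyloxy)methyl]-3-methylbutanal | O=C[C@@H](C(C)C)COCc1ccccc1 | intermediate
8 | tributyl(propa-1,2-dien-1-yl)stannane | C=C=C[Sn](CCCC)(CCCC)CCCC | starting material
9 | (2S,3R)-1-(benzyloxy)-2-(propan-2-yl)hex-5-yn-3-ol | C#CC[C@@H](O)[C@@H](C(C)C)COCc1ccccc1 | intermediate
10 | {[(2S,3R)-1-(benzyloxy)-2-(propan-2-yl)hex-5-yn-3-yl]oxy}(tert-butyl)dimethylsilane | C#CC[C@@H](O[Si](C)(C)C(C)(C)C)[C@@H](C(C)C)COCc1ccccc1 | intermediate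
11 | [(trimethylsilyl)methyl]magnesium chloride | C[Si](C)(C)C[Mg]Cl | starting material
12 | oxirane | C1CO1 | starting material
13 | [(1Z,4R,5S)-6-(benzyloxy)-4-[(tert-butyldimethylsilyl)oxy]-5-(propan-2-yl)-2-[(trimethylsilyl)methyl]hex-1-en-1-yl]copper | [Cu]/C=C(\C[Si](C)(C)C)C[C@@H](O[Si](C)(C)C(C)(C)C)[C@@H](C(C)C)COCc1ccccc1 | intermediate
14 | (3Z,6R,7S)-8-(benzyloxy)-6-[(tert-butyldimethylsilyl)oxy]-7-(propan-2-yl)-4-[(trimethylsilyl)methyl]oct-3-en-1-ol | OCC/C=C(\C[Si](C)(C)C)C[C@@H](O[Si](C)(C)C(C)(C)C)[C@@H](C(C)C)COCc1ccccc1 | intermediate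
15 | (3Z,6R,7S)-8-(benzyloxy)-6-[(tert-butyldimethylsilyl)oxy]-7-(propan-2-yl)-1-[(triethylsilyl)oxy]-4-[(trimethylsilyl)methyl]oct-3-ene | CC[Si](CC)(CC)OCC/C=C(\C[Si](C)(C)C)C[C@@H](O[Si](C)(C)C(C)(C)C)[C@@H](C(C)C)COCc1ccccc1 | intermediate
16 | (2S,3R,5Z)-3-[(tert-butyldimethylsilyl)oxy]-2-(propan-2-yl)-8-[(triethylsilyl)oxy]-5-[(trimethylsilyl)methyl]oct-5-en-1-ol | CC[Si](CC)(CC)OCC/C=C(\C[Si](C)(C)C)C[C@@H](O[Si](C)(C)C(C)(C)C)[C@@H](C(C)C)CO | intermediate
17 | (2R,3R,5Z)-3-[(tert-butyldimethylsilyl)oxy]-2-(propan-2-yl)-8-[(triethylsilyl)oxy]-5-[(trimethylsilyl)methyl]oct-5-enal | CC[Si](CC)(CC)OCC/C=C(\C[Si](C)(C)C)C[C@@H](O[Si](C)(C)C(C)(C)C)[C@@H](C(C)C)C=O | intermediate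
18 | 1-(triphenyl-λ5-phosphanylidene)propan-2-one | CC(=O)C=P(c1ccccc1)(c1ccccc1)c1ccccc1 | starting material
19 | (3E,5S,6R,8Z)-6-[(tert-butyldimethylsilyl)oxy]-5-(propan-2-yl)-11-[(triethylsilyl)oxy]-8-[(trimethylsilyl)methyl]undeca-3,8-dien-2-one | CC[Si](CC)(CC)OCC/C=C(\C[Si](C)(C)C)C[C@@H](O[Si](C)(C)C(C)(C)C)[C@@H](C(C)C)/C=C/C(C)=O | intermediate
20 | (3E,5S,6R,8Z)-6-[(tert-butyldimethylsilyl)oxy]-11-hydroxy-5-(propan-2-yl)-8-[(trimethylsilyl)methyl]undeca-3,8-dien-2-one | OCC/C=C(\C[Si](C)(C)C)C[C@@H](O[Si](C)(C)C(C)(C)C)[C@@H](C(C)C)/C=C/C(C)=O | intermediate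
21 | (3Z,6R,7S,8E)-6-[(tert-butyldimethylsilyl)oxy]-10-oxo-7-(propan-2-yl)-4-[(trimethylsilyl)methyl]undeca-3,8-dienal | O=CC/C=C(\C[Si](C)(C)C)C[C@@H](O[Si](C)(C)C(C)(C)C)[C@@H](C(C)C)/C=C/C(C)=O | intermediate
22 | trichloro{[1-{(1R,2S,3R,6R)-3-[(tert-butyldimethylsilyl)oxy]-5-methylidene-6-(2-oxoethyl)-2-(propan-2-yl)cyclohexyl}prop-1-en-2-yl]oxy}titanium | C=C1C[C@@H](O[Si](C)(C)C(C)(C)C)[C@@H](C(C)C)[C@H](C=C(C)O[Ti](Cl)(Cl)Cl)[C@H]1CC=O | intermediate
23 | 1-[(1R,2S,3aR,6R,7S,7aR)-6-[(tert-butyldimethylsilyl)oxy]-2-hydroxy-4-methylidene-7-(propan-2-yl)octahydro-1H-inden-1-yl]ethan-1-one | C=C1C[C@@H](O[Si](C)(C)C(C)(C)C)[C@@H](C(C)C)[C@@H]2[C@@H](C(C)=O)[C@@H](O)C[C@@H]12 | intermediate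
24 | (2Z)-2-methylbut-2-enoic acid | C/C=C(/C)C(=O)O | starting material
25 | (2Z)-2-methylbut-2-enoic 2,4,6-trichlorobenzoic anhydride | C/C=C(/C)C(=O)OC(=O)c1c(Cl)cc(Cl)cc1Cl | intermediate
26 | (1R,2S,3aR,6R,7S,7aR)-1-acetyl-6-[(tert-butyldimethylsilyl)oxy]-4-methylidene-7-(propan-2-yl)octahydro-1H-inden-2-yl (2Z)-2-methylbut-2-enoate | C=C1C[C@@H](O[Si](C)(C)C(C)(C)C)[C@@H](C(C)C)[C@@H]2[C@@H](C(C)=O)[C@@H](OC(=O)/C(C)=C\C)C[C@@H]12 | intermediate
27 | (1R,2S,3aR,6R,7S,7aR)-1-acetyl-6-hydroxy-4-methylidene-7-(propan-2-yl)octahydro-1H-inden-2-yl (2Z)-2-methylbut-2-enoate | C=C1C[C@@H](O)[C@@H](C(C)C)[C@@H]2[C@@H](C(C)=O)[C@@H](OC(=O)/C(C)=C\C)C[C@@H]12 | intermediate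
28 | methyl (2Z)-2-methylbut-2-enoate | C/C=C(/C)C(=O)OC | starting material
29 | (2Z)-2-methylbut-2-en-1-ol | C/C=C(/C)CO | intermediate
30 | [(2R,3S)-2,3-dimethyloxiran-2-yl]methanol | OC[C@@]1(C)O[C@H]1C | intermediate
31 | (2S,3S)-2,3-dimethyloxirane-2-carboxylic acid | OC(=O)[C@@]1(C)O[C@H]1C | intermediate
32 | (2S,3S)-2,3-dimethyloxirane-2-carboxylic 2,4,6-trichlorobenzoic anhydride | O=C(OC(=O)c1c(Cl)cc(Cl)cc1Cl)[C@@]1(C)O[C@H]1C | intermediate
33 | (1R,2S,3aR,6R,7S,7aR)-1-acetyl-4-methylidene-2-{[(2Z)-2-methylbut-2-enoyl]oxy}-7-(propan-2-yl)octahydro-1H-inden-6-yl (2S,3S)-2,3-dimethyloxirane-2-carboxylate | C=C1C[C@@H](OC(=O)[C@@]2(C)O[C@H]2C)[C@@H](C(C)C)[C@@H]2[C@@H](C(C)=O)[C@@H](OC(=O)/C(C)=C\C)C[C@@H]12 | target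

Total step count: 20. Longest linear sequence: 17 steps (steps 1–16, then step 20); steps 17–19 make the epoxy acid separately.

**Steps most likely to fail**

Step 14 (Sakurai–aldol cascade). What may go wrong:
- the allylsilane may be protodesilylated, or the β,γ double bond of the aldehyde may move into conjugation, before ring B closes;
- the cascade may stop after the conjugate allylation through protonation of the enolate;
- the aldehyde may undergo a competing Prins-type addition to the new exocyclic methylene;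
- an open aldol transition state may erode the cis selectivity at C2.

The fallback separates the two ring closures and uses known reaction types only. It sets out from enone 19, in which the future aldehyde is still a triethylsilyl ether. An EtAlCl2-promoted intramolecular Sakurai cyclization (toluene, −78 °C) would close ring B alone and give the ring-B ketone 1-[(1R,2S,3R,6R)-3-[(tert-butyldimethylsilyl)oxy]-5-methylidene-2-(propan-2-yl)-6-{2-[(triethylsilyl)oxy]ethyl}cyclohexyl]propan-2-one F1. PPTS in MeOH would give the alcohol 1-[(1R,2S,3R,6R)-3-[(tert-butyldimethylsilyl)oxy]-6-(2-hydroxyethyl)-5-methylidene-2-(propan-2-yl)cyclohexyl]propan-2-one F2. Dess–Martin oxidation would give the keto-aldehyde 1-[(1R,2S,3R,6R)-3-[(tert-butyldimethylsilyl)oxy]-5-methylidene-6-(2-oxoethyl)-2-(propan-2-yl)cyclohexyl]propan-2-one F3. Ring A would then be closed by a titanium-mediated direct aldol (TiCl4, i-Pr2NEt, CH2Cl2, −78 °C), a method known to enolize methyl alkyl ketones on the more substituted side and to react through a chelated, syn-selective transition state. This returns to the route at 23.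

Step 7 (silylmethyl-cupration and oxirane trapping). What may go wrong: the silylmethyl group may transfer sluggishly from copper to the alkyne, or the hindered alkenylcopper may be alkylated incompletely by oxirane.

The fallback sets out from alkyne 10 and fixes the alkene geometry with a temporary ring:
- Lithiation (n-BuLi) and opening of oxirane with BF3·OEt2 would give the homopropargylic alcohol (6R,7S)-8-(benzyloxy)-6-[(tert-butyldimethylsilyl)oxy]-7-(propan-2-yl)oct-3-yn-1-ol F4.
- Silylation with (Me2HSi)2NH would give the hydrosilyl ether {[(6R,7S)-8-(benzyloxy)-6-[(tert-butyldimethylsilyl)oxy]-7-(propan-2-yl)oct-3-yn-1-yl]oxy}dimethylsilane F5.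
- Ruthenium-catalysed intramolecular endo-dig trans-hydrosilylation ([Cp*Ru(MeCN)3]PF6, CH2Cl2) would give the cyclic alkenylsiloxane 3-{(2R,3S)-4-(benzyloxy)-2-[(tert-butyldimethylsilyl)oxy]-3-(propan-2-yl)butyl}-2,2-dimethyl-5,6-dihydro-2H-1,2-oxasiline F6, in which the ring holds silicon on the internal carbon cis to the CH2CH2O arm.
- Iododesilylation with N-iodosuccinimide, with retention, would give the alkenyl iodide (3Z,6R,7S)-8-(benzyloxy)-6-[(tert-butyldimethylsilyl)oxy]-4-iodo-7-(propan-2-yl)oct-3-en-1-ol F7.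
- Kumada coupling with Me3SiCH2MgCl (PdCl2(dppf), THF), again with retention, returns to the route at 14 with the same Z geometry.

Step 15 (angeloylation of the β-hydroxy ketone). What may go wrong: the Z-enoate may isomerize to the tiglate during acylation, or the new acyloxy group may undergo base-induced β-elimination next to the ketone at 75 °C.

The fallback sets out from 23 and builds the angelate on the molecule at room temperature or below:
- Esterification with but-2-ynoic acid (DCC, catalytic DMAP, CH2Cl2, 0 °C) would give (1R,2S,3aR,6R,7S,7aR)-1-acetyl-6-[(tert-butyldimethylsilyl)oxy]-4-methylidene-7-(propan-2-yl)octahydro-1H-inden-2-yl but-2-ynoate F8.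
- Palladium-catalysed syn hydrostannation (Bu3SnH, Pd(PPh3)4, THF) would give the α-stannyl crotonate (1R,2S,3aR,6R,7S,7aR)-1-acetyl-6-[(tert-butyldimethylsilyl)oxy]-4-methylidene-7-(propan-2-yl)octahydro-1H-inden-2-yl (2E)-2-(tributylstannyl)but-2-enoate F9, with the β-methyl cis to the ester carbonyl.
- Stille methylation (MeI, Pd2(dba)3, tri(2-furyl)phosphine, CuI, DMF, rt), with retention, returns to the route at 26.

**Further compounds**
F1 | step 14 | 1-[(1R,2S,3R,6R)-3-[(tert-butyldimethylsilyl)oxy]-5-methylidene-2-(propan-2-yl)-6-{2-[(triethylsilyl)oxy]ethyl}cyclohexyl]propan-2-one | C=C1C[C@@H](O[Si](C)(C)C(C)(C)C)[C@@H](C(C)C)[C@H](CC(C)=O)[C@H]1CCO[Si](CC)(CC)CC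
F2 | step 14 | 1-[(1R,2S,3R,6R)-3-[(tert-butyldimethylsilyl)oxy]-6-(2-hydroxyethyl)-5-methylidene-2-(propan-2-yl)cyclohexyl]propan-2-one | C=C1C[C@@H](O[Si](C)(C)C(C)(C)C)[C@@H](C(C)C)[C@H](CC(C)=O)[C@H]1CCO
F3 | step 14 | 1-[(1R,2S,3R,6R)-3-[(tert-butyldimethylsilyl)oxy]-5-methylidene-6-(2-oxoethyl)-2-(propan-2-yl)cyclohexyl]propan-2-one | C=C1C[C@@H](O[Si](C)(C)C(C)(C)C)[C@@H](C(C)C)[C@H](CC(C)=O)[C@H]1CC=O
F4 | step 7 | (6R,7S)-8-(benzyloxy)-6-[(tert-butyldimethylsilyl)oxy]-7-(propan-2-yl)oct-3-yn-1-ol | OCCC#CC[C@@H](O[Si](C)(C)C(C)(C)C)[C@@H](C(C)C)COCc1ccccc1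
F5 | step 7 | {[(6R,7S)-8-(benzyloxy)-6-[(tert-butyldimethylsilyl)oxy]-7-(propan-2-yl)oct-3-yn-1-yl]oxy}dimethylsilane | C[SiH](C)OCCC#CC[C@@H](O[Si](C)(C)C(C)(C)C)[C@@H](C(C)C)COCc1ccccc1
F6 | step 7 | 3-{(2R,3S)-4-(benzyloxy)-2-[(tert-butyldimethylsilyl)oxy]-3-(propan-2-yl)butyl}-2,2-dimethyl-5,6-dihydro-2H-1,2-oxasiline | C[Si]1(C)OCCC=C1C[C@@H](O[Si](C)(C)C(C)(C)C)[C@@H](C(C)C)COCc1ccccc1
F7 | step 7 | (3Z,6R,7S)-8-(benzyloxy)-6-[(tert-butyldimethylsilyl)oxy]-4-iodo-7-(propan-2-yl)oct-3-en-1-ol | OCC/C=C(\I)C[C@@H](O[Si](C)(C)C(C)(C)C)[C@@H](C(C)C)COCc1ccccc1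
F8 | step 15 | (1R,2S,3aR,6R,7S,7aR)-1-acetyl-6-[(tert-butyldimethylsilyl)oxy]-4-methylidene-7-(propan-2-yl)octahydro-1H-inden-2-yl but-2-ynoate | C=C1C[C@@H](O[Si](C)(C)C(C)(C)C)[C@@H](C(C)C)[C@@H]2[C@@H](C(C)=O)[C@@H](OC(=O)C#CC)C[C@@H]12
F9 | step 15 | (1R,2S,3aR,6R,7S,7aR)-1-acetyl-6-[(tert-butyldimethylsilyl)oxy]-4-methylidene-7-(propan-2-yl)octahydro-1H-inden-2-yl (2E)-2-(tributylstannyl)but-2-enoate | C=C1C[C@@H](O[Si](C)(C)C(C)(C)C)[C@@H](C(C)C)[C@@H]2[C@@H](C(C)=O)[C@@H](OC(=O)/C([Sn](CCCC)(CCCC)CCCC)=C\C)C[C@@H]12
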